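**Plan** (eudesmane numbering: ring A = C1–C5, C10; ring B = C5–C10; C11 = side-chain carbinol carbon)
- Retrosynthesis, end game: the 11-OH/C6=C7 array is taken back to an 8-oxo-7(11)-ene (Schenck ene reaction), and the two esters to the 3,4-diol.
- Retrosynthesis, ring B: C7–C8 and C5–C10 are cut together. The 3-methylbut-2-enoyl unit C8–C9=C10 is a 1,3-double electrophile. The skipped diene C4=C5–C6–C7=C11 is a 1,3-double nucleophile through its inner carbons C5 and C7, because its outer carbons C4 and C11 are the two tertiary carbons that end up oxygen-bearing.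
- Retrosynthesis, chain: the acyclic trienoic acid is cut at C3–C4 into aldehyde 2 (ozonolysis of methyl geranate) and an alkenyl metal from enyne 5.
- Forward: chain union at C3–C4, then in one operation ring A (C5–C10) followed by ring B (C7–C8), then diol release, angelate, acetate, photooxygenation.
- Stereochemistry: C3 by CBS reduction; C4, C5 and C10 from C3 in the key step (acetate participation, anti addition to the (E)-alkene, chair); alkene geometries from methyl geranate and syn-hydrozirconation; the (Z)-angelate is brought in intact.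

Key step: step 8

Assumption: commercial methyl geranate is used as the (2E) isomer; any (2Z) isomer is removed at aldehyde 2.

Step 1
Reactants: 1 methyl (2E)-3,7-dimethylocta-2,6-dienoate (methyl geranate)
Product: 2 methyl (2E)-3-methyl-6-oxohex-2-enoate
Conditions: O3 (1.0 equiv, Sudan Red 7B as indicator), CH2Cl2/MeOH, −78 °C; then Me2S, −78 °C → rt
Reagents that add atoms: ozone, [O-][O+]=O
Why: Ozone attacks the electron-rich trisubstituted C6=C7 alkene much faster than the ester-deactivated C2=C3 alkene, so one equivalent should cleave only the terminal isopropylidene group (chemoselective ozonolysis with reductive work-up).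

Step 2
Reactants: 3 prop-1-yn-1-ylmagnesium bromide; 4 1-bromo-3-methylbut-2-ene (prenyl bromide)
Product: 5 6-methylhept-5-en-2-yne
Conditions: CuI (5 mol %), THF, 0 °C → rt
Reagents that add atoms: none
Why: Copper-catalysed SN2 coupling of an alkynyl Grignard reagent with a primary allylic bromide should give the skipped enyne, attack at the unhindered CH2 terminus of the prenyl unit being favoured.

Step 3
Reactants: 5 6-methylhept-5-en-2-yne; 2 methyl (2E)-3-methyl-6-oxohex-2-enoate
Product: 8 rac-methyl (2E,7E)-6-hydroxy-3,7,11-trimethyldodeca-2,7,10-trienoate, via alkenylzirconocene chloride 6 (not isolated), via alkenyl(methyl)zinc 7 (not isolated)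
Conditions: 5 (1.5 equiv), Cp2Zr(H)Cl (1.4 equiv), CH2Cl2, rt; Me2Zn (1.4 equiv), −65 °C; 2, 0 °C; aq. NH4Cl
Reagents that add atoms: none
Why: syn-Hydrozirconation should place zirconium mainly on the less hindered, methyl-bearing alkyne carbon and so fix the (E)-trisubstituted alkene, and zirconium-to-zinc transmetalation gives an alkenylzinc that adds 1,2 to the aldehyde and leaves the enoate alone; the new carbinol centre is racemic and is corrected in steps 4 and 5.

Step 4
Reactants: 8 rac-methyl (2E,7E)-6-hydroxy-3,7,11-trimethyldodeca-2,7,10-trienoate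
Product: 9 methyl (2E,7E)-3,7,11-trimethyl-6-oxododeca-2,7,10-trienoate
Conditions: DMP (1.3 equiv), NaHCO3, CH2Cl2, 0 °C → rt
Reagents that add atoms: none
Why: Dess–Martin oxidation of the secondary allylic alcohol under buffered, non-basic conditions should give the enone without moving the skipped C10=C11 alkene into conjugation.

Step 5
Reactants: 9 methyl (2E,7E)-3,7,11-trimethyl-6-oxododeca-2,7,10-trienoate
Product: 10 methyl (2E,6R,7E)-6-hydroxy-3,7,11-trimethyldodeca-2,7,10-trienoate
Conditions: (S)-Me-CBS oxazaborolidine (0.2 equiv), BH3·SMe2 (0.7 equiv), THF, −30 °C; MeOH, then aqueous work-up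
Reagents that add atoms: none
Why: Corey–Bakshi–Shibata reduction, in which the α-methylalkenyl group acts as the large substituent so that the (S)-catalyst should deliver hydride to the face giving the (6R)-alcohol; catalysed ketone reduction is much faster than hydroboration of the trisubstituted alkenes or reduction of the ester.

Step 6
Reactants: 10 methyl (2E,6R,7E)-6-hydroxy-3,7,11-trimethyldodeca-2,7,10-trienoate
Product: 11 (2E,6R,7E)-6-hydroxy-3,7,11-trimethyldodeca-2,7,10-trienoic acid
Conditions: LiOH·H2O (3 equiv), THF/MeOH/H2O, rt; 1 M HCl to pH 3, 0 °C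
Reagents that add atoms: lithium hydroxide, [Li+].[OH-]
Why: Saponification of the methyl ester; nothing else in 10 is base-labile.

Step 7
Reactants: 11 (2E,6R,7E)-6-hydroxy-3,7,11-trimethyldodeca-2,7,10-trienoic acid
Product: 13 (2E,6R,7E)-6-acetoxy-3,7,11-trimethyldodeca-2,7,10-trienoic acid, via mixed acetic anhydride 12 (not isolated)
Conditions: Ac2O (3 equiv), pyridine, DMAP (5 mol %), CH2Cl2, 0 °C → rt; then H2O/THF, rt
Reagents that add atoms: acetic anhydride, CC(=O)OC(C)=O
Why: DMAP-catalysed acetylation of the allylic alcohol; the mixed anhydride formed at the carboxyl group is hydrolysed back to the acid in the aqueous stage.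

Step 8
Reactants: 13 (2E,6R,7E)-6-acetoxy-3,7,11-trimethyldodeca-2,7,10-trienoic acid
Product: 16 (3R,4S,5R,10R)-3-acetoxy-4-hydroxyeudesm-7(11)-en-8-one, via acid chloride 14 (not isolated), via acetoxonium chlorostannate 15 (not isolated)
Conditions: 1-chloro-N,N,2-trimethylprop-1-en-1-amine (1.2 equiv), CH2Cl2, 0 °C → rt; dilute to 0.01 M, SnCl4 (2.5 equiv), −78 → −30 °C; then H2O/THF, 0 °C
Reagents that add atoms: water, O
Why: Proposed new method: SnCl4 polarises the acyl chloride into a vinylogous acylium ion whose C10 is a ketene-stabilised tertiary cation; the (E)-C4=C5 alkene adds to it through C5 (ring A, 6-endo-trig with respect to C4=C5 and exo with respect to C9=C10), the C3 acetate carbonyl captures the emerging C4 cation anti to the new bond as a cis-fused acetoxonium ion (5-exo), and the ketene or acyl chloride left at C8 then acylates the C7=C11 alkene at C7 (ring B, 6-exo-trig, the C11 cation losing H+ to give the conjugated isopropylidene ketone), after which water opens the acetoxonium ion to the hydroxy acetate. The closest known reaction types are the Lewis acid-induced conjugate addition of alkenes to unsaturated carbonyl compounds, the tandem Friedel–Crafts alkylation–acylation of arenes by 3-methylbut-2-enoyl chloride (indanone synthesis) and the Friedel–Crafts cyclisation of citronelloyl chloride to pulegone-type ketones, combined here with Woodward–Prévost-type acetoxy participation. C4 is set cis to the C3 oxygen by the five-membered acetoxonium ring, C5 by anti addition across the (E)-alkene with the allylic acetate pseudo-axial (A(1,2) strain with the C4 methyl group plus anchimeric assistance), and C10 by a chair transition state with the acyl-bearing C9 branch equatorial and the methyl group axial (trans-decalin). The step needs Markovnikov regioselectivity at both alkenes and ring A closure before ring B: both alkenes are trisubstituted with their tertiary carbons C4 and C11 remote from C10 and C8, so only the two six-membered closures give tertiary cations, and acylation at C7 before ring A would need a ten-membered ring.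

Step 9
Reactants: 16 (3R,4S,5R,10R)-3-acetoxy-4-hydroxyeudesm-7(11)-en-8-one
Product: 17 (3R,4S,5R,10R)-3,4-dihydroxyeudesm-7(11)-en-8-one
Conditions: K2CO3 (1 equiv), MeOH, rt
Reagents that add atoms: none
Why: Methanolysis (transesterification) of the secondary acetate; the same conditions should also bring any 4-acetate regioisomer, isopropenyl isomer or C11 chloride from step 8 onto 17 by acyl cleavage, base-mediated conjugation and E1cB loss of HCl.

Step 10
Reactants: 17 (3R,4S,5R,10R)-3,4-dihydroxyeudesm-7(11)-en-8-one; 18 angelic acid, (2Z)-2-methylbut-2-enoic acid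
Product: 20 (3R,4S,5R,10R)-3-(angeloyloxy)-4-hydroxyeudesm-7(11)-en-8-one, via angelic trichlorobenzoic anhydride 19 (not isolated)
Conditions: 18 (4 equiv), 2,4,6-trichlorobenzoyl chloride (4 equiv), Et3N (8 equiv), toluene, rt, 2 h; then 17, 80 °C
Reagents that add atoms: none
Why: Yamaguchi esterification through a pre-formed mixed anhydride and without a nucleophilic catalyst, conditions chosen to keep the (Z)-geometry of the angeloyl group; only the secondary C3 hydroxyl should react, the tertiary C4 hydroxyl being too hindered.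

Step 11
Reactants: 20 (3R,4S,5R,10R)-3-(angeloyloxy)-4-hydroxyeudesm-7(11)-en-8-one
Product: 21 (3R,4S,5R,10R)-4-acetoxy-3-(angeloyloxy)eudesm-7(11)-en-8-one
Conditions: Ac2O (5 equiv), Sc(OTf)3 (5 mol %), MeCN, −20 °C
Reagents that add atoms: acetic anhydride, CC(=O)OC(C)=O
Why: Lewis acid-catalysed acetylation of the hindered tertiary C4 alcohol at low temperature, which should leave the angelate and the enone untouched.

Step 12
Reactants: 21 (3R,4S,5R,10R)-4-acetoxy-3-(angeloyloxy)eudesm-7(11)-en-8-one
Product: 23 (3R,4S,5R,10R)-4-acetoxy-3-(angeloyloxy)-11-hydroxyeudesm-6-en-8-one (CNP0351454.1), via allylic hydroperoxide 22 (not isolated)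
Conditions: O2, tetraphenylporphyrin (1 mol %), CH2Cl2, visible light, 0 °C; then PPh3 (1.5 equiv), 0 °C → rt
Reagents that add atoms: dioxygen, O=O
Why: Schenck ene reaction of singlet oxygen with the s-cis enone, in which oxygen should bond to the β-carbon C11 and the allylic hydrogen is taken from C6 (the substituent geminal to the carbonyl group), moving the alkene to C6=C7; PPh3 then reduces the hydroperoxide to the tertiary alcohol, no stereocentre is formed, and C5 is not touched under these neutral conditions.

**Compound list**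
1 | methyl (2E)-3,7-dimethylocta-2,6-dienoate (methyl geranate) | COC(=O)/C=C(\C)CCC=C(C)C | starting material
2 | methyl (2E)-3-methyl-6-oxohex-2-enoate | COC(=O)/C=C(\C)CCC=O | intermediate
3 | prop-1-yn-1-ylmagnesium bromide | CC#C[Mg]Br | starting material
4 | 1-bromo-3-methylbut-2-ene (prenyl bromide) | CC(C)=CCBr | starting material
5 | 6-methylhept-5-en-2-yne | CC#CCC=C(C)C | intermediate
6 | chlorobis(cyclopentadienyl)[(2E)-6-methylhepta-2,5-dien-2-yl]zirconium | C/C(=C\CC=C(C)C)[Zr](Cl)(C1C=CC=C1)C1C=CC=C1 | intermediate (not isolated)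
7 | methyl[(2E)-6-methylhepta-2,5-dien-2-yl]zinc | C[Zn]/C(C)=C/CC=C(C)C | intermediate (not isolated)
8 | rac-methyl (2E,7E)-6-hydroxy-3,7,11-trimethyldodeca-2,7,10-trienoate | COC(=O)/C=C(\C)CCC(O)/C(C)=C/CC=C(C)C | intermediate
9 | methyl (2E,7E)-3,7,11-trimethyl-6-oxododeca-2,7,10-trienoate | COC(=O)/C=C(\C)CCC(=O)/C(C)=C/CC=C(C)C | intermediate
10 | methyl (2E,6R,7E)-6-hydroxy-3,7,11-trimethyldodeca-2,7,10-trienoate | COC(=O)/C=C(\C)CC[C@@H](O)/C(C)=C/CC=C(C)C | intermediate
11 | (2E,6R,7E)-6-hydroxy-3,7,11-trimethyldodeca-2,7,10-trienoic acid | OC(=O)/C=C(\C)CC[C@@H](O)/C(C)=C/CC=C(C)C | intermediate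
12 | acetic (2E,6R,7E)-6-acetoxy-3,7,11-trimethyldodeca-2,7,10-trienoic anhydride | CC(=O)OC(=O)/C=C(\C)CC[C@@H](OC(C)=O)/C(C)=C/CC=C(C)C | intermediate (not isolated)
13 | (2E,6R,7E)-6-acetoxy-3,7,11-trimethyldodeca-2,7,10-trienoic acid | OC(=O)/C=C(\C)CC[C@@H](OC(C)=O)/C(C)=C/CC=C(C)C | intermediate
14 | (2E,6R,7E)-6-acetoxy-3,7,11-trimethyldodeca-2,7,10-trienoyl chloride | ClC(=O)/C=C(\C)CC[C@@H](OC(C)=O)/C(C)=C/CC=C(C)C | intermediate (not isolated)
15 | cis-fused 2-methyl-1,3-dioxolan-2-ylium (acetoxonium) ion bridging O3 and O4 of the 7(11)-en-8-one, as pentachlorostannate | CC1=[O+][C@@H]2CC[C@]3(C)CC(=O)C(=C(C)C)C[C@H]3[C@]2(C)O1.Cl[Sn-](Cl)(Cl)(Cl)Cl | intermediate (not isolated)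
16 | (3R,4S,5R,10R)-3-acetoxy-4-hydroxyeudesm-7(11)-en-8-one (3α-OAc, 4α-OH, 5α-H, 10β-Me) | CC(=O)O[C@@H]1CC[C@]2(C)CC(=O)C(=C(C)C)C[C@H]2[C@]1(C)O | intermediate
17 | (3R,4S,5R,10R)-3,4-dihydroxyeudesm-7(11)-en-8-one | O[C@@H]1CC[C@]2(C)CC(=O)C(=C(C)C)C[C@H]2[C@]1(C)O | intermediate
18 | angelic acid, (2Z)-2-methylbut-2-enoic acid | C/C=C(/C)C(O)=O | starting material
19 | (2Z)-2-methylbut-2-enoic 2,4,6-trichlorobenzoic anhydride | C/C=C(/C)C(=O)OC(=O)c1c(Cl)cc(Cl)cc1Cl | intermediate (not isolated)
20 | (3R,4S,5R,10R)-3-(angeloyloxy)-4-hydroxyeudesm-7(11)-en-8-one | C/C=C(/C)C(=O)O[C@@H]1CC[C@]2(C)CC(=O)C(=C(C)C)C[C@H]2[C@]1(C)O | intermediate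
21 | (3R,4S,5R,10R)-4-acetoxy-3-(angeloyloxy)eudesm-7(11)-en-8-one | C/C=C(/C)C(=O)O[C@@H]1CC[C@]2(C)CC(=O)C(=C(C)C)C[C@H]2[C@]1(C)OC(C)=O | intermediate
22 | (3R,4S,5R,10R)-4-acetoxy-3-(angeloyloxy)-11-hydroperoxyeudesm-6-en-8-one | C/C=C(/C)C(=O)O[C@@H]1CC[C@]2(C)CC(=O)C(C(C)(C)OO)=C[C@H]2[C@]1(C)OC(C)=O | intermediate (not isolated)
23 | (3R,4S,5R,10R)-4-acetoxy-3-(angeloyloxy)-11-hydroxyeudesm-6-en-8-one (CNP0351454.1) | C/C=C(/C)C(=O)O[C@@H]1CC[C@]2(C)CC(=O)C(C(C)(C)O)=C[C@H]2[C@]1(C)OC(C)=O | target

**Count**
Total steps: 12. Longest linear sequence: 11 steps (step 1 or step 2, then steps 3 to 12).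

**Steps most likely to fail**

Step 8. What may go wrong: the Lewis acid may ionise or tie up the allylic acetate before the C4=C5 alkene has added to C10; intermolecular acylation may outrun the conjugate addition; or discrimination between axial and equatorial placement of the C9 branch at C10 may be poor, giving the cis-fused isomer. Fallback, setting out from 13 and returning at 17: the acid chloride 14 (made as in step 8) is reduced with LiAlH(OtBu)3 in THF at −78 °C to (2E,6R,7E)-6-acetoxy-3,7,11-trimethyldodeca-2,7,10-trienal F1. Me2AlCl in CH2Cl2 (−78 → 0 °C, then water) is then used for the known Lewis acid-induced conjugate addition of an alkene to an enal, again with acetoxonium capture. The resulting aldehyde closes ring B by the carbonyl-ene reaction known from citronellal, giving (3R,4S,5R,10R)-3-acetoxyeudesm-11-ene-4,8-diol F2. Dess–Martin oxidation gives the isopropenyl ketone (3R,4S,5R,10R)-3-acetoxy-4-hydroxyeudesm-11-en-8-one F3. K2CO3 in MeOH then conjugates the alkene and removes the acetate to give 17.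

Step 12. What may go wrong: hydrogen abstraction from a methyl group of the isopropylidene unit with oxygen delivered to C7, or an ene reaction slow enough for the angelate alkene to compete or for the angelate to photo-isomerise. Fallback, setting out from 21 and returning at 23: Weitz–Scheffer-type nucleophilic epoxidation (t-BuOOH, DBU, CH2Cl2) gives (3R,4S,5R,10R)-4-acetoxy-3-(angeloyloxy)-7,11-epoxyeudesman-8-one F4. Reductive opening at C7 with PhSeSePh/NaBH4/AcOH in EtOH (phenylselenide reduction of an epoxy ketone to a β-hydroxy ketone) gives (3R,4S,5R,10R)-4-acetoxy-3-(angeloyloxy)-11-hydroxyeudesman-8-one F5. IBX in DMSO at 70 °C then dehydrogenates the ketone towards C6, the only side with hydrogens that can be lost because C10 is quaternary, to give 23.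

Step 10. What may go wrong: Z to E isomerisation of the activated angeloyl group (tiglate formation), or no acylation of the hindered axial alcohol. Fallback, setting out from 17 and returning at 20: the C3 hydroxyl is esterified with 2-[bis(2,2,2-trifluoroethoxy)phosphoryl]propanoic acid (DCC, DMAP, CH2Cl2) to give the phosphonate ester (3R,4S,5R,10R)-3-{2-[bis(2,2,2-trifluoroethoxy)phosphoryl]propanoyloxy}-4-hydroxyeudesm-7(11)-en-8-one F6. Still–Gennari olefination with acetaldehyde (KN(SiMe3)2, 18-crown-6, THF, −78 °C) then builds the (Z)-2-methylbut-2-enoate in place to give 20.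

Further compounds
F1 | step 8 | (2E,6R,7E)-6-acetoxy-3,7,11-trimethyldodeca-2,7,10-trienal | O=C/C=C(\C)CC[C@@H](OC(C)=O)/C(C)=C/CC=C(C)C
F2 | step 8 | (3R,4S,5R,10R)-3-acetoxyeudesm-11-ene-4,8-diol (C7 and C8 as formed in the ene closure, not defined) | CC(=O)O[C@@H]1CC[C@]2(C)CC(O)C(C(C)=C)C[C@H]2[C@]1(C)O
F3 | step 8 | (3R,4S,5R,10R)-3-acetoxy-4-hydroxyeudesm-11-en-8-one (C7 not defined) | CC(=O)O[C@@H]1CC[C@]2(C)CC(=O)C(C(C)=C)C[C@H]2[C@]1(C)O
F4 | step 12 | (3R,4S,5R,10R)-4-acetoxy-3-(angeloyloxy)-7,11-epoxyeudesman-8-one (C7 not defined) | C/C=C(/C)C(=O)O[C@@H]1CC[C@]2(C)CC(=O)C3(OC3(C)C)C[C@H]2[C@]1(C)OC(C)=O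
F5 | step 12 | (3R,4S,5R,10R)-4-acetoxy-3-(angeloyloxy)-11-hydroxyeudesman-8-one (C7 not defined) | C/C=C(/C)C(=O)O[C@@H]1CC[C@]2(C)CC(=O)C(C(C)(C)O)C[C@H]2[C@]1(C)OC(C)=O
F6 | step 10 | (3R,4S,5R,10R)-3-{2-[bis(2,2,2-trifluoroethoxy)phosphoryl]propanoyloxy}-4-hydroxyeudesm-7(11)-en-8-one | CC(C(=O)O[C@@H]1CC[C@]2(C)CC(=O)C(=C(C)C)C[C@H]2[C@]1(C)O)P(=O)(OCC(F)(F)F)OCC(F)(F)F
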